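The readings were computed from invented constants.

I started from the constants the readings allow, and first from the zero of the scale. If every step is first order, percent of the charge at a given time doesn't depend on the charge, so the ratio of two runs at equal time is one. The beta and eta runs differ 2.21-fold in charge, yet their target ratio at 12.0 h read 1.02.

| flask | substrate | remark | time |
|---|---|---|---|
| eta | 0.34 M | run made earlier |  |
| beta | 0.75 M | run made earlier |  |
| flask | 0.50 M |  | 12 h |

| run | time / h | target / % | intermediate D / % |
|---|---|---|---|
| eta | 1.00 | 9 | 1 |
| eta | 1.50 | 14 | 0 |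
| eta | 2.50 | 28 | 0 |
| eta | 4.00 | 39 | 3 |
| eta | 8.00 | 54 | 9 |
| eta | 12.0 | 60 | 14 |
| beta | 2.00 | 21 | 1 |
| beta | 4.00 | 42 | 0 |
| beta | 6.00 | 50 | 5 |
| beta | 8.00 | 54 | 6 |
| beta | 10.0 | 59 | 12 |
| beta | 12.0 | 61 | 12 |

(standard deviation of a reading: 2 percentage points)



- concentration of target at 12 h, in M
- concentration of intermediate D at 12 h, in M
- concentration of intermediate B at 12 h, in M

So I pooled the two runs and expected the flask to follow them. Target read 40.5 % at 4.00 h and 54.0 % at 8.00 h. In an exponential rise, the gain over the second of two equal intervals, divided by the gain over the first, is exp(−kΔ). This k, the rise constant or apparent first-order rate constant of target, came to 0.275 h⁻¹, with a plateau of 60.8 %.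

The ladder followed. Target rose with a rise time of 3.64 h. D came later: at 4.00 h it read 1.50 % against a scatter of 2 percentage points, less than target's 40.5 %. The flask's 12 h was 3.30 rise times, so the rise constant put target at 58.5 %. The pooled readings there gave 60.5 %, and I committed to those. D, pooled the same way, went from 7.50 % at 8.00 h to 13.0 % at 12 h. B was never read. The charge less target and D left 26.5 %, which I took as an upper estimate for B.

The forecast gave 0.302 M, 0.065 M and 0.11 M for target, D and B, calling the last “the least certain value”.

The flask gave target 59.7 %, D 13.2 % and B 10.3 %, that is 0.299 M, 0.0658 M and 0.0514 M.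

    intermediate C → target (k = 1.50 h⁻¹)
    intermediate B ⇌ intermediate D (K = 1.70, k = 0.440 h⁻¹)
    intermediate A → intermediate B (k = 0.110 h⁻¹)
    intermediate C ⇌ intermediate E (K = 0.380, k = 0.0770 h⁻¹)
    substrate → intermediate C (k = 0.210 h⁻¹)
    substrate → intermediate A (k = 0.130 h⁻¹)

Of the 27.1 % of the flask that was neither target nor D, intermediate A held 14.1 %, more than B. The rise constant's 58.5 % stood 1.2 points below this flask's target. For the neighbour flask, same charge, read at 5.0 h, the same constant gave 45.4 %, and that flask held 45.8 %.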